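The route rests on cutting the C3–C4 bond of ring A (labdane numbering). Ring B is taken from (R)-carvone: its stereocentre is C5, its isopropenyl group already holds quaternary C4 with both methyls, and its α′ carbon becomes quaternary C10. The key step exploits this gem-dimethyl C4 next to the C5–C10 ring fusion: hydrogen-atom transfer from Fe(acac)3/PhSiH3 turns the isopropenyl group into the tertiary C4 radical, which adds to an acrylate arm on C10 and closes ring A as a trans-decalin in one operation. The precursor is carvone carrying methyl and 2-(methoxycarbonyl)allyl groups on the α′ carbon. The side chain follows by two palladium-catalysed couplings.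

Key step: step 3

Remark: labdane numbering is used throughout (decalin C1–C10, side chain C11–C18 with the carboxyl carbon as C18); the two C2 epimers formed in step 3 are carried on together, because C2 becomes a methylene in step 5.

Step 1
Reactants: 1 (R)-(−)-carvone; 2 iodomethane
Product: 4 (5R)-2,6-dimethyl-5-(prop-1-en-2-yl)cyclohex-2-en-1-one (6-methylcarvone; both C6 epimers), via lithium dienolate of carvone 3 (not isolated)
Conditions: LiN(i-Pr)2, THF, −78 °C; then MeI, −78 → 0 °C
Reagents that add atoms: iodomethane 2, CI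
Why: Kinetic deprotonation at the α′ methylene (the future C10) gives the cross-conjugated dienolate, which is C-methylated (enolate alkylation); the new centre forms as an epimer mixture that is of no consequence because step 2 makes it planar again.

Step 2
Reactants: 4 6-methylcarvone (C6 epimers); 5 methyl 2-(bromomethyl)acrylate
Product: 7 methyl 2-{[(1S,6S)-1,3-dimethyl-2-oxo-6-(prop-1-en-2-yl)cyclohex-3-en-1-yl]methyl}prop-2-enoate (methyl cis to isopropenyl), via tetrasubstituted lithium enolate 6 (not isolated)
Conditions: LiN(i-Pr)2, THF, −78 °C; then 5, −78 → −30 °C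
Reagents that add atoms: methyl 2-(bromomethyl)acrylate 5, C=C(CBr)C(=O)OC
Why: Enolate alkylation with a very reactive allylic bromide (SN2 and SN2′ give the same product); the electrophile should approach the enolate face opposite to the neighbouring C5 isopropenyl group, which sets quaternary C10 with the methyl cis and the acrylate arm trans to isopropenyl.

Step 3
Reactants: 7 dialkylated carvone
Product: 8 methyl (4aS,8aS)-4,4,7,8a-tetramethyl-8-oxo-1,2,3,4,4a,5,8,8a-octahydronaphthalene-2-carboxylate (trans-decalin; both C2 epimers)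
Conditions: Fe(acac)3 (30 mol%), PhSiH3, EtOH/HOCH2CH2OH, 60 °C
Reagents that add atoms: none
Why: An Fe–H species formed from Fe(acac)3 and PhSiH3 transfers a hydrogen atom to the CH2 terminus of the isopropenyl group, which leaves the tertiary C4 radical with both methyls in place; this nucleophilic radical adds to the unsubstituted acrylate terminus C3, and the α-ester radical at C2 is reduced by divalent iron and protonated by ethanol. The closest known reaction type is the iron-catalysed reductive olefin coupling, a hydrogen-atom-transfer Giese addition that builds quaternary carbons, used here intramolecularly. Ring A closes in the 6-endo-trig mode, because attack at the CH2 end is favoured by the polarity of the acrylate and gives a stabilised tertiary α-ester radical, whereas 5-exo attack at the ester-bearing carbon would give a primary radical. The ring fusion is not created here: C5 comes from carvone and C10 from step 2 with the C4 and C1 branches trans on ring B, so only the trans-decalin can form, while the single new centre C2 arises from unselective protonation and is erased in step 5. The step needs hydrogen-atom transfer to the isopropenyl olefin in preference to the enone and the acrylate, which polarity matching secures, since the Fe–H species reacts fastest with the electron-rich 1,1-disubstituted olefin and the electron-poor olefins act only as acceptors, of which only the acrylate lies within reach of C4 through a six-membered transition state.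

Step 4
Reactants: 8 bicyclic enone ester (C2 epimers)
Product: 9 (4aS,8aS)-4,4,7,8a-tetramethyl-8-oxo-1,2,3,4,4a,5,8,8a-octahydronaphthalene-2-carboxylic acid (both C2 epimers)
Conditions: LiOH, THF/MeOH/H2O, rt; then aq. HCl
Reagents that add atoms: lithium hydroxide, [Li+].[OH-]
Why: Saponification of an unhindered secondary methyl ester; the enone and the non-enolisable C10 are inert to aqueous hydroxide at room temperature.

Step 5
Reactants: 9 enone acid (C2 epimers)
Product: 11 (4aS,8aS)-2,5,5,8a-tetramethyl-4a,5,6,7,8,8a-hexahydronaphthalen-1(4H)-one, via Barton ester 10 (not isolated)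
Conditions: N-hydroxypyridine-2-thione, DCC, DMAP (cat.), CH2Cl2, rt, dark; then t-BuSH, visible light, rt
Reagents that add atoms: none
Why: Barton reductive decarboxylation: the O-acyl thiohydroxamate fragments under visible light to the secondary C2 radical, which takes hydrogen from t-BuSH, so C2 becomes a methylene and both epimers converge on one enone.

Step 6
Reactants: 11 decalin enone
Product: 13 (4aS,8aS)-2,5,5,8a-tetramethyl-3,4,4a,5,6,7,8,8a-octahydronaphthalen-1-yl trifluoromethanesulfonate, via lithium enolate 12 (not isolated)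
Conditions: LiBH(s-Bu)3, THF, −78 °C; then PhNTf2, −78 °C → rt
Reagents that add atoms: N-phenylbis(trifluoromethanesulfonimide), O=S(=O)(N(c1ccccc1)S(=O)(=O)C(F)(F)F)C(F)(F)F
Why: Conjugate hydride addition to the enone, whose β-carbon C7 carries no substituent beyond the ring (as in carvone itself) and whose carbonyl is shielded by quaternary C10, gives the C8–C9 enolate regiospecifically, and O-sulfonylation with PhNTf2 traps it as the tetrasubstituted enol triflate; no stereocentre is formed.

Step 7
Reactants: 14 (4-bromobut-1-yn-1-yl)trimethylsilane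
Product: 15 [4-(trimethylsilyl)but-3-yn-1-yl]zinc bromide (used as a titrated solution)
Conditions: Zn, I2 (5 mol%), DMA, 80 °C
Reagents that add atoms: zinc, [Zn]
Why: Direct insertion of iodine-activated zinc into a primary C–Br bond in a polar amide solvent gives the homopropargylic alkylzinc bromide, which has no β-leaving group and tolerates the silyl alkyne.

Step 8
Reactants: 13 enol triflate; 15 alkylzinc bromide
Product: 16 trimethyl{4-[(4aS,8aS)-2,5,5,8a-tetramethyl-3,4,4a,5,6,7,8,8a-octahydronaphthalen-1-yl]but-1-yn-1-yl}silane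
Conditions: Pd(dppf)Cl2 (5 mol%), LiCl, THF/DMA, 60 °C
Reagents that add atoms: [4-(trimethylsilyl)but-3-yn-1-yl]zinc bromide 15, C[Si](C)(C)C#CCC[Zn]Br
Why: Negishi coupling of an alkenyl triflate with a primary alkylzinc halide forms the C9–C11 bond; the wide-bite-angle diphosphine favours reductive elimination over β-hydride elimination, and the silyl cap keeps the alkyne out of the palladium cycle.

Step 9
Reactants: 16 silyl alkyne
Product: 17 (4aS,8aS)-1-(but-3-yn-1-yl)-2,5,5,8a-tetramethyl-3,4,4a,5,6,7,8,8a-octahydronaphthalene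
Conditions: K2CO3, MeOH/THF, rt
Reagents that add atoms: none
Why: Carbonate-mediated methanolysis of the alkynyl C–Si bond frees the terminal alkyne needed for carbometalation; the rest of the molecule is a base-stable hydrocarbon.

Step 10
Reactants: 18 methyl (S)-3-hydroxy-2-methylpropanoate
Product: 19 methyl (S)-3-[(tert-butyldimethylsilyl)oxy]-2-methylpropanoate
Conditions: TBSCl, imidazole, CH2Cl2, 0 °C → rt
Reagents that add atoms: tert-butyldimethylsilyl chloride, CC(C)(C)[Si](C)(C)Cl
Why: Standard silylation of a primary alcohol under imidazole catalysis, mild enough to leave the α-stereocentre of the ester untouched.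

Step 11
Reactants: 19 silyl ether ester
Product: 20 (S)-3-[(tert-butyldimethylsilyl)oxy]-2-methylpropanal (used crude at once)
Conditions: i-Bu2AlH (1.1 equiv), CH2Cl2, −78 °C; aq. potassium sodium tartrate
Reagents that add atoms: none
Why: Half-reduction of the ester at low temperature stops at the tetrahedral aluminium hemiacetal, which releases the aldehyde only on work-up; the α-stereocentre should be retained if the aldehyde is not chromatographed or stored.

Step 12
Reactants: 20 α-methyl aldehyde
Product: 21 (R,E)-tert-butyl[(4-iodo-2-methylbut-3-en-1-yl)oxy]dimethylsilane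
Conditions: CrCl2, CHI3, THF, 0 °C → rt
Reagents that add atoms: iodoform, IC(I)I
Why: Takai olefination: the geminal dichromium species formed from CHI3 adds to the aldehyde and eliminates to the E-iodoalkene, and the non-basic medium should not epimerise the adjacent stereocentre (its descriptor changes to R only through the priority rules).

Step 13
Reactants: 17 terminal alkyne; 21 E-iodoalkene
Product: 23 tert-butyl{[(2R,3E,5E)-2,6-dimethyl-8-[(4aS,8aS)-2,5,5,8a-tetramethyl-3,4,4a,5,6,7,8,8a-octahydronaphthalen-1-yl]octa-3,5-dien-1-yl]oxy}dimethylsilane, via alkenylalane 22 (not isolated)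
Conditions: AlMe3, Cp2ZrCl2 (25 mol%), CH2Cl2, rt; then 21, Pd(PPh3)4 (5 mol%), ZnCl2 (30 mol%), THF, rt
Reagents that add atoms: trimethylaluminium, C[Al](C)C; E-iodoalkene 21, I/C=C/[C@@H](C)CO[Si](C)(C)C(C)(C)C
Why: Zirconium-catalysed methylalumination (Negishi carboalumination) adds methyl and aluminium syn across the terminal alkyne with methyl on the internal carbon, which fixes the E trisubstituted C13=C14 olefin, and palladium/zinc-catalysed cross-coupling of the alkenylalane with the E-iodoalkene proceeds with retention at both partners to form C14–C15 and the E,E-diene; C17 is not involved.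

Step 14
Reactants: 23 diene silyl ether
Product: 24 (2R,3E,5E)-2,6-dimethyl-8-[(4aS,8aS)-2,5,5,8a-tetramethyl-3,4,4a,5,6,7,8,8a-octahydronaphthalen-1-yl]octa-3,5-dien-1-ol
Conditions: Bu4NF, THF, 0 °C → rt
Reagents that add atoms: none
Why: Fluoride-driven cleavage of the primary silyl ether; the diene and the tetrasubstituted olefin are inert to fluoride.

Step 15
Reactants: 24 dienyl alcohol
Product: 25 (2R,3E,5E)-2,6-dimethyl-8-[(4aS,8aS)-2,5,5,8a-tetramethyl-3,4,4a,5,6,7,8,8a-octahydronaphthalen-1-yl]octa-3,5-dienal (used crude at once)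
Conditions: Dess–Martin periodinane, NaHCO3, CH2Cl2, 0 °C
Reagents that add atoms: none
Why: Dess–Martin oxidation under bicarbonate buffering is non-basic and stops at the aldehyde, so the α-stereocentre beside the β,γ-olefin should survive if the aldehyde is carried on without delay.

Step 16
Reactants: 25 dienyl aldehyde
Product: 26 (2R,3E,5E)-2,6-dimethyl-8-[(4aS,8aS)-2,5,5,8a-tetramethyl-3,4,4a,5,6,7,8,8a-octahydronaphthalen-1-yl]octa-3,5-dienoic acid (target)
Conditions: NaClO2, NaH2PO4, 2-methyl-2-butene, t-BuOH/H2O, 0 °C → rt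
Reagents that add atoms: sodium chlorite, [Na+].[O-]Cl=O
Why: Pinnick oxidation in a weakly acidic buffer converts the aldehyde to the acid without enolisation, and the excess 2-methyl-2-butene scavenges hypochlorous acid before it can attack the diene or the tetrasubstituted olefin.

Compound list
1 | (R)-(−)-carvone, (5R)-2-methyl-5-(prop-1-en-2-yl)cyclohex-2-en-1-one | CC1=CC[C@H](CC1=O)C(C)=C | starting material
2 | iodomethane | CI | starting material
3 | lithium (3R)-6-methyl-3-(prop-1-en-2-yl)cyclohexa-1,5-dien-1-olate (cross-conjugated dienolate of 1, carvone stereocentre unchanged) | CC1=CC[C@@H](C(C)=C)C=C1O[Li] | intermediate (not isolated)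
4 | (5R)-2,6-dimethyl-5-(prop-1-en-2-yl)cyclohex-2-en-1-one, both C6 epimers | CC1=CC[C@@H](C(C)=C)C(C)C1=O | intermediate
5 | methyl 2-(bromomethyl)acrylate | C=C(CBr)C(=O)OC | starting material
6 | lithium (3S)-2,6-dimethyl-3-(prop-1-en-2-yl)cyclohexa-1,5-dien-1-olate (tetrasubstituted enolate of 4, carvone stereocentre unchanged) | CC1=CC[C@@H](C(C)=C)C(C)=C1O[Li] | intermediate (not isolated)
7 | methyl 2-{[(1S,6S)-1,3-dimethyl-2-oxo-6-(prop-1-en-2-yl)cyclohex-3-en-1-yl]methyl}prop-2-enoate (methyl cis, acrylate arm trans to isopropenyl) | CC1=CC[C@@H](C(C)=C)[C@](C)(CC(=C)C(=O)OC)C1=O | intermediate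
8 | methyl (4aS,8aS)-4,4,7,8a-tetramethyl-8-oxo-1,2,3,4,4a,5,8,8a-octahydronaphthalene-2-carboxylate, trans-fused (5α-H, 10β-methyl), both C2 epimers | CC1=CC[C@H]2C(C)(C)CC(C(=O)OC)C[C@]2(C)C1=O | intermediate
9 | (4aS,8aS)-4,4,7,8a-tetramethyl-8-oxo-1,2,3,4,4a,5,8,8a-octahydronaphthalene-2-carboxylic acid, both C2 epimers | CC1=CC[C@H]2C(C)(C)CC(C(=O)O)C[C@]2(C)C1=O | intermediate
10 | 2-thioxopyridin-1(2H)-yl ester of 9 (Barton ester) | CC1=CC[C@H]2C(C)(C)CC(C(=O)ON3C=CC=CC3=S)C[C@]2(C)C1=O | intermediate (not isolated)
11 | (4aS,8aS)-2,5,5,8a-tetramethyl-4a,5,6,7,8,8a-hexahydronaphthalen-1(4H)-one | CC1=CC[C@H]2C(C)(C)CCC[C@]2(C)C1=O | intermediate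
12 | lithium (4aS,8aS)-2,5,5,8a-tetramethyl-3,4,4a,5,6,7,8,8a-octahydronaphthalen-1-olate | CC1=C(O[Li])[C@@]2(C)CCCC(C)(C)[C@@H]2CC1 | intermediate (not isolated)
13 | (4aS,8aS)-2,5,5,8a-tetramethyl-3,4,4a,5,6,7,8,8a-octahydronaphthalen-1-yl trifluoromethanesulfonate | CC1=C(OS(=O)(=O)C(F)(F)F)[C@@]2(C)CCCC(C)(C)[C@@H]2CC1 | intermediate
14 | (4-bromobut-1-yn-1-yl)trimethylsilane | C[Si](C)(C)C#CCCBr | starting material
15 | [4-(trimethylsilyl)but-3-yn-1-yl]zinc bromide | C[Si](C)(C)C#CCC[Zn]Br | intermediate
16 | trimethyl{4-[(4aS,8aS)-2,5,5,8a-tetramethyl-3,4,4a,5,6,7,8,8a-octahydronaphthalen-1-yl]but-1-yn-1-yl}silane | CC1=C(CCC#C[Si](C)(C)C)[C@@]2(C)CCCC(C)(C)[C@@H]2CC1 | intermediate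
17 | (4aS,8aS)-1-(but-3-yn-1-yl)-2,5,5,8a-tetramethyl-3,4,4a,5,6,7,8,8a-octahydronaphthalene | CC1=C(CCC#C)[C@@]2(C)CCCC(C)(C)[C@@H]2CC1 | intermediate
18 | methyl (S)-3-hydroxy-2-methylpropanoate | COC(=O)[C@@H](C)CO | starting material
19 | methyl (S)-3-[(tert-butyldimethylsilyl)oxy]-2-methylpropanoate | COC(=O)[C@@H](C)CO[Si](C)(C)C(C)(C)C | intermediate
20 | (S)-3-[(tert-butyldimethylsilyl)oxy]-2-methylpropanal | O=C[C@@H](C)CO[Si](C)(C)C(C)(C)C | intermediate
21 | (R,E)-tert-butyl[(4-iodo-2-methylbut-3-en-1-yl)oxy]dimethylsilane | I/C=C/[C@@H](C)CO[Si](C)(C)C(C)(C)C | intermediate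
22 | dimethyl{(1E)-2-methyl-4-[(4aS,8aS)-2,5,5,8a-tetramethyl-3,4,4a,5,6,7,8,8a-octahydronaphthalen-1-yl]but-1-en-1-yl}alane | CC1=C(CC/C(C)=C/[Al](C)C)[C@@]2(C)CCCC(C)(C)[C@@H]2CC1 | intermediate (not isolated)
23 | tert-butyl{[(2R,3E,5E)-2,6-dimethyl-8-[(4aS,8aS)-2,5,5,8a-tetramethyl-3,4,4a,5,6,7,8,8a-octahydronaphthalen-1-yl]octa-3,5-dien-1-yl]oxy}dimethylsilane | CC1=C(CC/C(C)=C/C=C/[C@@H](C)CO[Si](C)(C)C(C)(C)C)[C@@]2(C)CCCC(C)(C)[C@@H]2CC1 | intermediate
24 | (2R,3E,5E)-2,6-dimethyl-8-[(4aS,8aS)-2,5,5,8a-tetramethyl-3,4,4a,5,6,7,8,8a-octahydronaphthalen-1-yl]octa-3,5-dien-1-ol | CC1=C(CC/C(C)=C/C=C/[C@@H](C)CO)[C@@]2(C)CCCC(C)(C)[C@@H]2CC1 | intermediate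
25 | (2R,3E,5E)-2,6-dimethyl-8-[(4aS,8aS)-2,5,5,8a-tetramethyl-3,4,4a,5,6,7,8,8a-octahydronaphthalen-1-yl]octa-3,5-dienal | CC1=C(CC/C(C)=C/C=C/[C@@H](C)C=O)[C@@]2(C)CCCC(C)(C)[C@@H]2CC1 | intermediate
26 | (2R,3E,5E)-2,6-dimethyl-8-[(4aS,8aS)-2,5,5,8a-tetramethyl-3,4,4a,5,6,7,8,8a-octahydronaphthalen-1-yl]octa-3,5-dienoic acid | CC1=C(CC/C(C)=C/C=C/[C@@H](C)C(=O)O)[C@@]2(C)CCCC(C)(C)[C@@H]2CC1 | target

Total step count: 16.
Longest linear sequence: 12 steps (steps 1–6, 8, 9 and 13–16, from (R)-carvone).

Steps most likely to fail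

Step 3 (key step). The Fe–H species may transfer hydrogen to the acrylate, or the C4 radical may be reduced before it cyclises, so that the isopropenyl group is merely hydrogenated and ring A stays open. Fallback: setting out from 7, Markovnikov addition of HBr (HBr/AcOH, 0 °C) to the isopropenyl group should give the tertiary bromide F1. Slow addition of Bu3SnH with AIBN in benzene at 80 °C would then form the same C4 radical by bromine-atom abstraction, with no metal hydride present that could touch the acrylate. The same 6-endo closure onto C3 comes back to the route at 8.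

Step 8. Transmetalation and reductive elimination may be slow at the alkenylpalladium crowded by quaternary C10 and the C8 methyl, so that β-hydride elimination of the alkyl partner or loss of the triflate by S–O cleavage takes over. Fallback: setting out from 13, methoxycarbonylation (Pd(OAc)2, dppp, CO, Et3N, MeOH/DMF, 70 °C) places the small C11 unit on C9 as the methyl ester F2. Reduction with i-Bu2AlH gives the allylic alcohol F3, and PBr3 converts it into the allylic bromide F4. Alkylation of 3-(trimethylsilyl)prop-2-yn-1-yllithium (from 1-(trimethylsilyl)propyne and n-BuLi, THF, −78 °C) with F4 forms C11–C12 and comes back to the route at 16.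

Step 13. Transfer of the trisubstituted alkenyl group from aluminium to palladium may be sluggish in the one-flask sequence, so that protodemetalation or homocoupling competes with diene formation. Fallback: setting out from 17 and 19, the alkenylalane 22 is made as in step 13, converted into its ate complex with n-BuLi and trapped with paraformaldehyde to give the allylic alcohol F5, which MnO2 oxidises to the enal F6. In parallel, 19 is reduced with excess i-Bu2AlH to the alcohol F7, converted by Mitsunobu reaction with 1-phenyl-1H-tetrazole-5-thiol into the sulfide F8 and oxidised (H2O2, (NH4)6Mo7O24) to the sulfone F9. Julia–Kocienski olefination of F6 with F9 (KN(SiMe3)2, DME, −60 °C) should form the E C15=C16 olefin and comes back to the route at 23.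

Further compounds
F1 | step 3 | methyl 2-{[6-(2-bromopropan-2-yl)-1,3-dimethyl-2-oxocyclohex-3-en-1-yl]methyl}prop-2-enoate, ring stereocentres as in 7 | CC1=CC[C@@H](C(C)(C)Br)[C@](C)(CC(=C)C(=O)OC)C1=O
F2 | step 8 | methyl (4aS,8aS)-2,5,5,8a-tetramethyl-3,4,4a,5,6,7,8,8a-octahydronaphthalene-1-carboxylate | CC1=C(C(=O)OC)[C@@]2(C)CCCC(C)(C)[C@@H]2CC1
F3 | step 8 | [(4aS,8aS)-2,5,5,8a-tetramethyl-3,4,4a,5,6,7,8,8a-octahydronaphthalen-1-yl]methanol | CC1=C(CO)[C@@]2(C)CCCC(C)(C)[C@@H]2CC1
F4 | step 8 | (4aS,8aS)-1-(bromomethyl)-2,5,5,8a-tetramethyl-3,4,4a,5,6,7,8,8a-octahydronaphthalene | CC1=C(CBr)[C@@]2(C)CCCC(C)(C)[C@@H]2CC1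
F5 | step 13 | (2E)-3-methyl-5-[(4aS,8aS)-2,5,5,8a-tetramethyl-3,4,4a,5,6,7,8,8a-octahydronaphthalen-1-yl]pent-2-en-1-ol | CC1=C(CC/C(C)=C/CO)[C@@]2(C)CCCC(C)(C)[C@@H]2CC1
F6 | step 13 | (2E)-3-methyl-5-[(4aS,8aS)-2,5,5,8a-tetramethyl-3,4,4a,5,6,7,8,8a-octahydronaphthalen-1-yl]pent-2-enal | CC1=C(CC/C(C)=C/C=O)[C@@]2(C)CCCC(C)(C)[C@@H]2CC1
F7 | step 13 | (R)-3-[(tert-butyldimethylsilyl)oxy]-2-methylpropan-1-ol | OC[C@@H](C)CO[Si](C)(C)C(C)(C)C
F8 | step 13 | 5-{[(S)-3-[(tert-butyldimethylsilyl)oxy]-2-methylpropyl]sulfanyl}-1-phenyl-1H-tetrazole | c1ccccc1-n1nnnc1SC[C@@H](C)CO[Si](C)(C)C(C)(C)C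
F9 | step 13 | 5-{[(S)-3-[(tert-butyldimethylsilyl)oxy]-2-methylpropyl]sulfonyl}-1-phenyl-1H-tetrazole | O=S(=O)(C[C@@H](C)CO[Si](C)(C)C(C)(C)C)c1nnnn1-c1ccccc1
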